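**Plan**
1. Retrosynthetic cuts, in order: the lactol O–H (back to an (S)-1-phenylethyl acetal), the B3–CH2OH carbon–carbon bond, the depsidone ester C(=O)–O bond at B2, the B5–B6 bond of ring B (aldol), the chain bonds C6–C7 and C4–C5 (two Claisen acylations), and the O–CH2 bond of an aryloxyacetate.
2. Ring B, the hexasubstituted benzene, is counted from the ether carbon: B1 (O-aryl), B2 (O-acyl), B3 (CH2OH), B4 (OH), B5 (lactone C=O), B6 (lactol carbon). With a carboxyl at B5, oxygens at B4 and B2 and a carbon branch at B6 it is a resorcylate in the polyketide pattern. B1 lies between B2 and B6, so it maps onto C6 of an octanoate chain (C1 ester to C8 acetal carbon), the α-carbon of an aryloxyacetyl unit flanked by the C5 and C7 ketones.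
3. The tetra-ortho-substituted diaryl ether therefore needs no aryl coupling: its C–O bond is laid down by phenol alkylation and ring B is aromatized around it.
4. Forward order: ring A comes from methyl atrarate; the chain is joined O–C6, then C4–C5, then C6–C7. Ring B closes in step 8, the five-membered lactol ring in step 10 and the seven-membered depsidone ring in step 12.
5. The ring A carboxyl travels as a tert-butyl ester, because a less hindered ester ortho to the aryloxyacetyl carbanions would invite Dieckmann closure to a benzofuran-3-one.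
6. The only stereocenter, the (R)-lactol carbon, comes from separating the diastereomeric (S)-1-phenylethyl acetals (step 12) and from neutral hydrogenolysis with retention (step 14).

Key step: step 8

Assumption: a 3-hydroxyphthalide can racemize through its 2-formylbenzoic acid tautomer, so the (R)-lactol is taken to hold its configuration only when released and kept under neutral, aprotic, cool conditions or as the solid; step 14 is designed for this.

**Route**

Step 1
Reactants: 1 methyl atrarate (methyl 2,4-dihydroxy-3,6-dimethylbenzoate)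
Product: 2 methyl 2-hydroxy-4-methoxy-3,6-dimethylbenzoate
Conditions: MeI (1.1 equiv), K2CO3, acetone, reflux
Reagents that add atoms: iodomethane, CI
Why: Williamson ether synthesis in which the 4-OH, the more acidic and accessible phenol, reacts while the 2-OH stays tied in a hydrogen bond to the ester carbonyl.

Step 2
Reactants: 2 methyl 2-hydroxy-4-methoxy-3,6-dimethylbenzoate
Product: 3 2-hydroxy-4-methoxy-3,6-dimethylbenzoic acid
Conditions: KOH, DMSO–H2O, 90 °C; then cold 1 M HCl
Reagents that add atoms: potassium hydroxide, [K+].[OH-]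
Why: Saponification of a di-ortho-substituted benzoate needs the poorly solvated hydroxide of hot aqueous DMSO, and cold acidification keeps the electron-rich salicylic acid from decarboxylating.

Step 3
Reactants: 3 2-hydroxy-4-methoxy-3,6-dimethylbenzoic acid
Product: 4 tert-butyl 2-hydroxy-4-methoxy-3,6-dimethylbenzoate
Conditions: Cl3CC(=NH)OtBu (2 equiv), CH2Cl2–cyclohexane, rt
Reagents that add atoms: tert-butyl 2,2,2-trichloroacetimidate, CC(C)(C)OC(=N)C(Cl)(Cl)Cl
Why: Trichloroacetimidate esterification, in which the acid protonates the imidate and the carboxylate oxygen captures the tert-butyl cation, so crowding at the acyl carbon is irrelevant and the phenol, which would need a Lewis acid, stays free.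

Step 4
Reactants: 4 tert-butyl 2-hydroxy-4-methoxy-3,6-dimethylbenzoate; 5 methyl bromoacetate
Product: 6 tert-butyl 4-methoxy-2-(2-methoxy-2-oxoethoxy)-3,6-dimethylbenzoate
Conditions: K2CO3, DMF, 50 °C
Reagents that add atoms: none
Why: Williamson alkylation of the hindered 2-OH with a very reactive α-bromo ester sets the future diaryl ether C–O bond as an alkyl aryl ether, and the di-ortho-substituted tert-butyl ester cannot be attacked by the product enolate (no Dieckmann closure).

Step 5
Reactants: 6 tert-butyl 4-methoxy-2-(2-methoxy-2-oxoethoxy)-3,6-dimethylbenzoate; 7 tert-butyl acetoacetate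
Product: 9 tert-butyl 6-[2-(tert-butoxycarbonyl)-5-methoxy-3,6-dimethylphenoxy]-3,5-dioxohexanoate, via dilithium dianion 8 (not isolated)
Conditions: 7 (2.5 equiv), LiN(iPr)2 (5 equiv), THF, 0 °C; 6, −78 to 0 °C; AcOH
Reagents that add atoms: none
Why: Claisen condensation of the acetoacetate dianion through its γ-carbon with the unhindered, inductively activated methyl ester forms C4–C5, while excess dianion absorbs the acidic protons of 9 and the tert-butyl benzoate is too hindered to react.

Step 6
Reactants: 10 methyl dimethoxyacetate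
Product: 11 N,2,2-trimethoxy-N-methylacetamide (Weinreb amide of dimethoxyacetic acid)
Conditions: MeNH(OMe)·HCl, iPrMgCl, THF, −20 °C
Reagents that add atoms: N,O-dimethylhydroxylamine hydrochloride, CNOC.Cl
Why: Weinreb amide synthesis by aminolysis of the ester with the chloromagnesium amide, a standard conversion that leaves the acetal untouched.

Step 7
Reactants: 9 tert-butyl 6-[2-(tert-butoxycarbonyl)-5-methoxy-3,6-dimethylphenoxy]-3,5-dioxohexanoate; 11 N,2,2-trimethoxy-N-methylacetamide
Product: 13 tert-butyl 6-[2-(tert-butoxycarbonyl)-5-methoxy-3,6-dimethylphenoxy]-8,8-dimethoxy-3,5,7-trioxooctanoate (keto form drawn), via trilithium trianion 12 (not isolated)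
Conditions: LiN(iPr)2 (3.05 equiv), THF, −78 to 0 °C; 11 (1.2 equiv), −78 to −20 °C; AcOH, −78 °C; used crude
Reagents that add atoms: none
Why: Polyanion Claisen acylation in which the last-formed, least stabilized carbanion C6 attacks the Weinreb amide to form C6–C7; the chelated tetrahedral adduct lasts until the cold quench, so no fourth equivalent of base is present to metalate the ring A methyl group ortho to the ester, and C6 is an enolizable methine without fixed configuration.

Step 8
Reactants: 13 tert-butyl 6-[2-(tert-butoxycarbonyl)-5-methoxy-3,6-dimethylphenoxy]-8,8-dimethoxy-3,5,7-trioxooctanoate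
Product: 15 tert-butyl 3-[2-(tert-butoxycarbonyl)-5-methoxy-3,6-dimethylphenoxy]-2-(dimethoxymethyl)-4,6-dihydroxybenzoate, via cyclic aldol adduct 14 (not isolated)
Conditions: Et3N (5 equiv), 4 Å MS, CH2Cl2, 0 °C to rt; pH 6 phosphate wash
Reagents that add atoms: none
Why: Et3N equilibrates the enolates of 13, and C2, between the tert-butyl ester and the C3 ketone, adds to the C7 ketone, the most electrophilic carbonyl because of the adjacent acetal carbon, to give aldol 14, which loses one molecule of water by E1cB (C2–H is doubly activated) and tautomerizes at C3 and C5 to the two phenols. The closest known reaction type is the biomimetic aldol aromatization of 3,5,7-triketo esters and diketo-dioxinones to resorcylates under mild base, in which a 6-aryloxy substituent has not yet been tried. Ring B closes through the C2–C7 bond (B5–B6) in a 6-exo-trig mode at the carbonyl, 6-enolendo with respect to the C2=C3 enolate, which is allowed for six-membered rings. The stereocenters of 14 are transient and vanish on aromatization, so no stereocontrol is needed. C-aldol closure must win over Claisen closure of C6 onto C1, lactonization to a 4-hydroxy-2-pyrone and O-closure to a 4-pyranone: the tert-butyl ester is a poor acyl donor, Claisen closure would make C6 quaternary and bar aromatization, and the acid-free medium keeps the pyranone hemiketal reversible while aromatization is irreversible. The sieves bind the released water so that no hydroxide cleaves the dimethoxyacetyl group by retro-Claisen reaction, and the ring A tert-butyl ester is inert to the C6 enolate.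

Step 9
Reactants: 15 tert-butyl 3-[2-(tert-butoxycarbonyl)-5-methoxy-3,6-dimethylphenoxy]-2-(dimethoxymethyl)-4,6-dihydroxybenzoate
Product: 16 tert-butyl 3-[2-(tert-butoxycarbonyl)-5-methoxy-3,6-dimethylphenoxy]-2-(dimethoxymethyl)-5-formyl-4,6-dihydroxybenzoate
Conditions: MgCl2, Et3N, (CH2O)n, MeCN, reflux; aq citric acid
Reagents that add atoms: paraformaldehyde (formaldehyde unit), C=O
Why: Magnesium-mediated ortho-formylation of phenols (Casnati–Skattebøl reaction) delivers formaldehyde within the magnesium phenoxide to B3, the only free position of ring B and ortho to both phenols; ring A has no phenol to direct attack, and the basic medium spares the acetal and both tert-butyl esters.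

Step 10
Reactants: 16 tert-butyl 3-[2-(tert-butoxycarbonyl)-5-methoxy-3,6-dimethylphenoxy]-2-(dimethoxymethyl)-5-formyl-4,6-dihydroxybenzoate
Product: 17 2-[(6-formyl-3,5,7-trihydroxy-1-oxo-1,3-dihydroisobenzofuran-4-yl)oxy]-4-methoxy-3,6-dimethylbenzoic acid (racemic lactol)
Conditions: CF3CO2H–CH2Cl2–H2O (10:10:1), 0 °C to rt
Reagents that add atoms: water, O
Why: Acidolysis of both tert-butyl esters and hydrolysis of the acetal occur in one operation, the freed B6 aldehyde and B5 carboxyl close at once to the racemic 3-hydroxyphthalide (ring–chain tautomerism), and ring B has no free position for tert-butylation.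

Step 11
Reactants: 17 2-[(6-formyl-3,5,7-trihydroxy-1-oxo-1,3-dihydroisobenzofuran-4-yl)oxy]-4-methoxy-3,6-dimethylbenzoic acid; 18 (S)-1-phenylethanol
Product: 19 2-({6-formyl-5,7-dihydroxy-1-oxo-3-[(S)-1-phenylethoxy]-1,3-dihydroisobenzofuran-4-yl}oxy)-4-methoxy-3,6-dimethylbenzoic acid (both configurations at the acetal carbon)
Conditions: 18 (3 equiv), PPTS (cat.), 4 Å MS, ClCH2CH2Cl, 50 °C
Reagents that add atoms: none
Why: Acid-catalysed pseudo-ester (cyclic acetal) formation of a 3-hydroxyphthalide with a secondary alcohol, in which PPTS is too weak to ionize 18 or to esterify the di-ortho-substituted ring A acid, the chelated B3 aldehyde does not acetalize, and the acetal carbon forms in both configurations.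

Step 12
Reactants: 19 2-({6-formyl-5,7-dihydroxy-1-oxo-3-[(S)-1-phenylethoxy]-1,3-dihydroisobenzofuran-4-yl}oxy)-4-methoxy-3,6-dimethylbenzoic acid
Product: 20 depsidone aldehyde: the ring A carbonyl esterified to the B2 oxygen, CHO at B3, OH at B4, and the (R)-acetal carbon at B6 bearing the (S)-1-phenylethoxy group
Conditions: DCC (1.2 equiv), CH2Cl2 (0.005 M), rt; SiO2 chromatography, then crystallization of the (R)-acetal diastereomer
Reagents that add atoms: none
Why: Carbodiimide (Steglich-type) lactonization at high dilution, in which only the B2 phenol, ortho to the ether oxygen, can reach the activated ring A carboxyl (seven-membered ring) and the pseudo-ester keeps the B5 carboxyl silent; the configuration of the acetal carbon is secured here by separating the two rigid diastereomers, with the (S)-phenylethyl carbon as internal reference for an X-ray assignment.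

Step 13
Reactants: 20 depsidone aldehyde with the (R)-acetal carbon
Product: 21 depsidone alcohol: as 20 but with CH2OH at B3
Conditions: NaBH4 (1 equiv), THF–EtOH, −30 °C; AcOH
Reagents that add atoms: none
Why: Chemoselective borohydride reduction, since the aldehyde is far more electrophilic than the hindered depsidone ester and the phenoxide-deactivated phthalide carbonyl; low temperature and the acid quench prevent acyl migration to the new alkoxide, and the acetal stereocenter has no pathway to epimerize.

Step 14
Reactants: 21 depsidone alcohol with the (R)-acetal carbon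
Product: 22 target CNP0321962.1, (R)-lactol
Conditions: H2 (1 atm), Pd/C, EtOAc, 0 °C to rt; filtration, cold evaporation
Reagents that add atoms: none
Why: Hydrogenolysis of the benzyl-type C–O bond on the auxiliary side (as for benzyl glycosides) leaves all four bonds of the acetal carbon intact, so the (R) configuration is retained; the hexasubstituted ring B keeps its own benzylic C–O bonds off the metal surface, and the neutral aprotic medium slows ring–chain racemization.

**Compound list**
1 | methyl atrarate (methyl 2,4-dihydroxy-3,6-dimethylbenzoate) | COC(=O)c1c(C)cc(O)c(C)c1O | starting material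
2 | methyl 2-hydroxy-4-methoxy-3,6-dimethylbenzoate | COC(=O)c1c(C)cc(OC)c(C)c1O | intermediate
3 | 2-hydroxy-4-methoxy-3,6-dimethylbenzoic acid | OC(=O)c1c(C)cc(OC)c(C)c1O | intermediate
4 | tert-butyl 2-hydroxy-4-methoxy-3,6-dimethylbenzoate | CC(C)(C)OC(=O)c1c(C)cc(OC)c(C)c1O | intermediate
5 | methyl bromoacetate | COC(=O)CBr | starting material
6 | tert-butyl 4-methoxy-2-(2-methoxy-2-oxoethoxy)-3,6-dimethylbenzoate | CC(C)(C)OC(=O)c1c(C)cc(OC)c(C)c1OCC(=O)OC | intermediate
7 | tert-butyl acetoacetate | CC(=O)CC(=O)OC(C)(C)C | starting material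
8 | dilithium dianion (bis-enolate) of 7 | [Li+].[Li+].C=C([O-])C=C([O-])OC(C)(C)C | intermediate
9 | tert-butyl 6-[2-(tert-butoxycarbonyl)-5-methoxy-3,6-dimethylphenoxy]-3,5-dioxohexanoate | CC(C)(C)OC(=O)c1c(C)cc(OC)c(C)c1OCC(=O)CC(=O)CC(=O)OC(C)(C)C | intermediate
10 | methyl dimethoxyacetate | COC(OC)C(=O)OC | starting material
11 | N,2,2-trimethoxy-N-methylacetamide | CON(C)C(=O)C(OC)OC | intermediate
12 | trilithium trianion (tris-enolate) of 9 | [Li+].[Li+].[Li+].CC(C)(C)OC(=O)c1c(C)cc(OC)c(C)c1OC=C([O-])C=C([O-])C=C([O-])OC(C)(C)C | intermediate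
13 | tert-butyl 6-[2-(tert-butoxycarbonyl)-5-methoxy-3,6-dimethylphenoxy]-8,8-dimethoxy-3,5,7-trioxooctanoate (C6 not configurationally fixed) | COc1cc(C)c(C(=O)OC(C)(C)C)c(OC(C(=O)C(OC)OC)C(=O)CC(=O)CC(=O)OC(C)(C)C)c1C | intermediate
14 | tert-butyl 3-aryloxy-2-(dimethoxymethyl)-2-hydroxy-4,6-dioxocyclohexane-1-carboxylate (aldol adduct, transient stereocenters undefined) | COc1cc(C)c(C(=O)OC(C)(C)C)c(OC2C(=O)CC(=O)C(C(=O)OC(C)(C)C)C2(O)C(OC)OC)c1C | intermediate
15 | tert-butyl 3-[2-(tert-butoxycarbonyl)-5-methoxy-3,6-dimethylphenoxy]-2-(dimethoxymethyl)-4,6-dihydroxybenzoate | COc1cc(C)c(C(=O)OC(C)(C)C)c(Oc2c(O)cc(O)c(C(=O)OC(C)(C)C)c2C(OC)OC)c1C | intermediate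
16 | 5-formyl derivative of 15 | COc1cc(C)c(C(=O)OC(C)(C)C)c(Oc2c(O)c(C=O)c(O)c(C(=O)OC(C)(C)C)c2C(OC)OC)c1C | intermediate
17 | 2-[(6-formyl-3,5,7-trihydroxy-1-oxo-1,3-dihydroisobenzofuran-4-yl)oxy]-4-methoxy-3,6-dimethylbenzoic acid (racemic) | COc1cc(C)c(C(=O)O)c(Oc2c(O)c(C=O)c(O)c3c2C(O)OC3=O)c1C | intermediate
18 | (S)-1-phenylethanol | C[C@H](O)c1ccccc1 | starting material
19 | (S)-1-phenylethyl pseudo-ester of 17 (epimers at the acetal carbon) | COc1cc(C)c(C(=O)O)c(Oc2c(O)c(C=O)c(O)c3c2C(O[C@@H](C)c4ccccc4)OC3=O)c1C | intermediate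
20 | depsidone aldehyde, (R)-acetal carbon, (S)-1-phenylethoxy | COc1cc(C)c2c(c1C)Oc1c(c(C=O)c(O)c3c1[C@H](O[C@@H](C)c4ccccc4)OC3=O)OC2=O | intermediate
21 | depsidone alcohol, (R)-acetal carbon, (S)-1-phenylethoxy | COc1cc(C)c2c(c1C)Oc1c(c(CO)c(O)c3c1[C@H](O[C@@H](C)c4ccccc4)OC3=O)OC2=O | intermediate
22 | CNP0321962.1, (R)-lactol | COc1cc(C)c2c(c1C)Oc1c(c(CO)c(O)c3c1[C@H](O)OC3=O)OC2=O | target

**Step count**
Total step count: 14.
Longest linear sequence: 13 (steps 1–5 and 7–14, from methyl atrarate).

**Steps most likely to fail**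

Step 8.
- What may go wrong: the chain may rest as its unreactive C6 enolate, close through oxygen to a 4-pyranone, or lose the dimethoxyacetyl group by retro-Claisen cleavage before the C2–C7 bond forms.
- Fallback (sets out from 4, returns at 17): the same bond is closed from a dioxinone-locked chain, in which the C3 oxygen is tied into a ring and cannot form a pyranone.
- Alkylating 4 with 2-chloro-N-methoxy-N-methylacetamide (K2CO3, DMF) should give the aryloxyacetic Weinreb amide F1.
- The lithium dienolate of 2,2,6-trimethyl-4H-1,3-dioxin-4-one (LiN(SiMe3)2, THF, −78 °C) is acylated by F1 to the keto-dioxinone F2.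
- The dianion of F2 (LiN(iPr)2, 2 equiv) is acylated by 11 to the diketo-dioxinone F3.
- Et3N in CH2Cl2 should aromatize F3, with the dioxinone CH as nucleophile, to the acetonide-bridged resorcylate F4.
- Formylation as in step 9 gives the formyl acetonide F5.
- Warm aqueous CF3CO2H should strip the ring A tert-butyl ester and the acetal, and the freed aldehyde hydrate should open the neighbouring dioxinone carbonyl with loss of acetone to reach 17.

Step 7.
- What may go wrong: metalation of the ring A methyl group ortho to the ester, incomplete third deprotonation, acylation at C2 instead of C6, or slow attack at the crowded C6 carbanion may erode the acylation.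
- Fallback (sets out from 6, returns at 13): the C6–C7 bond is made at a lower oxidation level from a simple mono-enolate.
- The lithium enolate of 6 (LiN(iPr)2, THF, −78 °C) adds to anhydrous 2,2-dimethoxyacetaldehyde to give the aldol ester F6 as a diastereomer mixture, which is of no consequence.
- Et3SiCl and imidazole give the silyl ether F7.
- Claisen condensation with dianion 8, as in step 5, gives the 7-silyloxy diketo ester F8.
- Buffered HF·pyridine frees the 7-hydroxy diketo ester F9.
- IBX oxidation of the β-hydroxy ketone delivers 13.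

Step 14.
- What may go wrong: the lactol or hydroxymethyl benzylic C–O bonds may be over-reduced, the hindered secondary benzylic ether may cleave slowly, and the configuration may erode by ring–chain tautomerism on the catalyst.
- Fallback (sets out from 17, returns at 22): the auxiliary is changed to one removed by light instead of hydrogen.
- Treating 17 with (S)-1-(2-nitrophenyl)ethanol under the conditions of step 11 gives the nitrophenylethyl pseudo-ester F10.
- DCC lactonization and separation, as in step 12, give the (R)-acetal depsidone aldehyde F11 and its (S)-acetal epimer F12.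
- NaBH4 reduction of F11, as in step 13, gives the depsidone alcohol F13.
- Irradiation of F13 at 365 nm in MeCN cleaves the o-nitrobenzyl-type C–O bond under neutral conditions without touching the acetal carbon and releases 22.

**Further compounds**
F1 | step 8 | tert-butyl 4-methoxy-2-{2-[methoxy(methyl)amino]-2-oxoethoxy}-3,6-dimethylbenzoate | CC(C)(C)OC(=O)c1c(C)cc(OC)c(C)c1OCC(=O)N(C)OC
F2 | step 8 | 6-(3-aryloxy-2-oxopropyl)-2,2-dimethyl-4H-1,3-dioxin-4-one | COc1cc(C)c(C(=O)OC(C)(C)C)c(OCC(=O)CC2=CC(=O)OC(C)(C)O2)c1C
F3 | step 8 | 6-(3-aryloxy-5,5-dimethoxy-2,4-dioxopentyl)-2,2-dimethyl-4H-1,3-dioxin-4-one | COc1cc(C)c(C(=O)OC(C)(C)C)c(OC(C(=O)C(OC)OC)C(=O)CC2=CC(=O)OC(C)(C)O2)c1C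
F4 | step 8 | 6-aryloxy-5-(dimethoxymethyl)-7-hydroxy-2,2-dimethyl-4H-benzo[d][1,3]dioxin-4-one | COc1cc(C)c(C(=O)OC(C)(C)C)c(Oc2c(O)cc3OC(C)(C)OC(=O)c3c2C(OC)OC)c1C
F5 | step 8 | 8-formyl derivative of F4 | COc1cc(C)c(C(=O)OC(C)(C)C)c(Oc2c(O)c(C=O)c3OC(C)(C)OC(=O)c3c2C(OC)OC)c1C
F6 | step 7 | methyl 2-aryloxy-3-hydroxy-4,4-dimethoxybutanoate (diastereomer mixture) | COc1cc(C)c(C(=O)OC(C)(C)C)c(OC(C(O)C(OC)OC)C(=O)OC)c1C
F7 | step 7 | methyl 2-aryloxy-4,4-dimethoxy-3-(triethylsilyloxy)butanoate | COc1cc(C)c(C(=O)OC(C)(C)C)c(OC(C(O[Si](CC)(CC)CC)C(OC)OC)C(=O)OC)c1C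
F8 | step 7 | tert-butyl 6-aryloxy-8,8-dimethoxy-3,5-dioxo-7-(triethylsilyloxy)octanoate | COc1cc(C)c(C(=O)OC(C)(C)C)c(OC(C(O[Si](CC)(CC)CC)C(OC)OC)C(=O)CC(=O)CC(=O)OC(C)(C)C)c1C
F9 | step 7 | tert-butyl 6-aryloxy-7-hydroxy-8,8-dimethoxy-3,5-dioxooctanoate | COc1cc(C)c(C(=O)OC(C)(C)C)c(OC(C(O)C(OC)OC)C(=O)CC(=O)CC(=O)OC(C)(C)C)c1C
F10 | step 14 | (S)-1-(2-nitrophenyl)ethyl pseudo-ester of 17 (epimers at the acetal carbon) | COc1cc(C)c(C(=O)O)c(Oc2c(O)c(C=O)c(O)c3c2C(O[C@@H](C)c4ccccc4[N+](=O)[O-])OC3=O)c1C
F11 | step 14 | depsidone aldehyde, (R)-acetal carbon, (S)-1-(2-nitrophenyl)ethoxy | COc1cc(C)c2c(c1C)Oc1c(c(C=O)c(O)c3c1[C@H](O[C@@H](C)c4ccccc4[N+](=O)[O-])OC3=O)OC2=O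
F12 | step 14 | (S)-acetal epimer of F11 | COc1cc(C)c2c(c1C)Oc1c(c(C=O)c(O)c3c1[C@@H](O[C@@H](C)c4ccccc4[N+](=O)[O-])OC3=O)OC2=O
F13 | step 14 | depsidone alcohol, (R)-acetal carbon, (S)-1-(2-nitrophenyl)ethoxy | COc1cc(C)c2c(c1C)Oc1c(c(CO)c(O)c3c1[C@H](O[C@@H](C)c4ccccc4[N+](=O)[O-])OC3=O)OC2=O
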